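Ring A is a pentasubstituted benzene in which C8 (bearing the formyl carbon), C7–O, C6–H and C5–OMe stand in a row, exactly the pattern of C3–C6 in methyl 4,6-dimethoxy-2-oxo-2H-pyran-3-carboxylate. The route therefore disconnects ring A at C8–C8a and C4a–C5: a siloxyalkyne supplies C8a with its oxygen and C4a with C4, the C3 stereocentre, ring B and the C2 oxygen already attached. One thermal Diels–Alder addition followed by CO2 loss closes ring A with every substituent placed. The alkyne arises from an enantioselective rhodium-catalysed arylation and ynolate homologation; ring C is closed afterwards and the ester is taken to the aldehyde.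

Key step: step 10

Remark: isoflavan numbering is used (O1, C2, C3, C4, C4a, C5 to C8, C8a), and the sense of induction in step 6 is assigned from the accepted face-selection model for BINAP–rhodium aryl additions to (E)-enoates; (R)-BINAP would be taken instead should the opposite sense be found.

Step 1
Reactants: 1 4-bromoresorcinol (4-bromobenzene-1,3-diol)
Product: 2 2-bromo-5-(triisopropylsilyloxy)phenol
Conditions: TIPSCl (1.0 equiv), imidazole, CH2Cl2, −20 → 0 °C
Reagents that add atoms: triisopropylsilyl chloride, CC(C)[Si](Cl)(C(C)C)C(C)C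
Why: Silyl ether formation in which the bulky silyl chloride should take the unhindered hydroxyl para to bromine and leave the hydroxyl flanked by bromine free for building the pyran ring of ring B.

Step 2
Reactants: 2 2-bromo-5-(triisopropylsilyloxy)phenol; 3 3-chloro-3-methylbut-1-yne
Product: 4 1-bromo-2-[(2-methylbut-3-yn-2-yl)oxy]-4-(triisopropylsilyloxy)benzene
Conditions: CuCl2·2H2O (cat.), DBU, MeCN, 0 °C
Reagents that add atoms: none
Why: Copper-catalysed O-propargylation of a phenol by a tertiary propargylic chloride, a mild etherification that works on ortho-substituted phenols and leaves the aryl silyl ether alone.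

Step 3
Reactants: 4 1-bromo-2-[(2-methylbut-3-yn-2-yl)oxy]-4-(triisopropylsilyloxy)benzene
Product: 6 8-bromo-2,2-dimethyl-5-(triisopropylsilyloxy)-2H-chromene, via allenylphenol 5 (not isolated)
Conditions: PhNEt2, 180 °C
Reagents that add atoms: none
Why: Aryl propargyl ether Claisen rearrangement followed by 1,5-hydrogen shift and oxa-6π electrocyclisation; bromine blocks one ortho position, so the shift can only reach the carbon between the two oxygens and the chromene is formed with the ring fusion that ring B needs.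

Step 4
Reactants: 6 8-bromo-2,2-dimethyl-5-(triisopropylsilyloxy)-2H-chromene
Product: 9 [2,2-dimethyl-5-(triisopropylsilyloxy)-2H-chromen-8-yl]boronic acid, via aryllithium 7 (not isolated), via lithium triisopropoxyborate 8 (not isolated)
Conditions: n-BuLi, THF, −78 °C; B(Oi-Pr)3, −78 °C → rt; 1 M HCl, 0 °C
Reagents that add atoms: triisopropyl borate, CC(C)OB(OC(C)C)OC(C)C; water, O
Why: Bromine–lithium exchange and trapping of the aryllithium by a borate ester, then hydrolysis of the borate complex, the standard route to arylboronic acids.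

Step 5
Reactants: 10 (tert-butyldimethylsilyloxy)acetaldehyde; 11 methyl (triphenylphosphoranylidene)acetate
Product: 12 methyl (2E)-4-(tert-butyldimethylsilyloxy)but-2-enoate
Conditions: CH2Cl2, rt
Reagents that add atoms: none
Why: Wittig olefination with a stabilised ylide, which should give the (E)-enoate that already carries the protected C2 oxygen.

Step 6
Reactants: 9 [2,2-dimethyl-5-(triisopropylsilyloxy)-2H-chromen-8-yl]boronic acid; 12 methyl (2E)-4-(tert-butyldimethylsilyloxy)but-2-enoate
Product: 13 methyl (3R)-4-(tert-butyldimethylsilyloxy)-3-[2,2-dimethyl-5-(triisopropylsilyloxy)-2H-chromen-8-yl]butanoate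
Conditions: [Rh(nbd)2]BF4 (2 mol %), (S)-BINAP, Et3N, dioxane/H2O (10:1), 30 → 50 °C
Reagents that add atoms: none
Why: Hayashi–Miyaura asymmetric 1,4-addition, in which transmetalation gives an aryl–rhodium species (monovalent rhodium) bound to (S)-BINAP that carbometalates the (E)-enoate on the enantioface left open by the ligand and so sets the future C3 as (R), after which water protonates the rhodium enolate under conditions mild enough for the aryl silyl ether and the ester.

Step 7
Reactants: 13 methyl (3R)-4-(tert-butyldimethylsilyloxy)-3-[2,2-dimethyl-5-(triisopropylsilyloxy)-2H-chromen-8-yl]butanoate; 14 dibromomethane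
Product: 17 (4R)-5-(tert-butyldimethylsilyloxy)-4-[2,2-dimethyl-5-(triisopropylsilyloxy)-2H-chromen-8-yl]-1-(triisopropylsilyloxy)pent-1-yne, via dibromo enolate 15 (not isolated), via lithium ynolate 16 (not isolated)
Conditions: CH2Br2, lithium 2,2,6,6-tetramethylpiperidide, THF, −78 °C; LiN(SiMe3)2; n-BuLi, −78 °C → rt; TIPSOTf, −78 → 0 °C
Reagents that add atoms: triisopropylsilyl trifluoromethanesulfonate, CC(C)[Si](OS(=O)(=O)C(F)(F)F)(C(C)C)C(C)C
Why: Kowalski ester homologation stopped at the ynolate, in which dibromomethyllithium acylation, enolisation, bromine–lithium exchange and carbenoid 1,2-shift give the ynolate that is O-silylated by the silyl triflate, while the stereocentre, β to the reacting carbonyl and not enolisable, is untouched.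

Step 8
Reactants: 18 malonyl dichloride
Product: 21 methyl 4-hydroxy-6-methoxy-2-oxo-2H-pyran-3-carboxylate, via chloropyrone acid chloride 19 (not isolated), via chloropyrone methyl ester 20 (not isolated)
Conditions: neat, 50 °C; then MeOH, 0 °C → reflux
Reagents that add atoms: methanol, CO
Why: Self-condensation of malonyl dichloride (C-acylation of one molecule by a second, then ring closure through the enolised acid chloride oxygen), followed by alcoholysis of the acid chloride and addition–elimination of methanol at C6, which is a vinylogous acid chloride carbon.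

Step 9
Reactants: 21 methyl 4-hydroxy-6-methoxy-2-oxo-2H-pyran-3-carboxylate
Product: 22 methyl 4,6-dimethoxy-2-oxo-2H-pyran-3-carboxylate
Conditions: Me2SO4, K2CO3, acetone, reflux
Reagents that add atoms: dimethyl sulfate, COS(=O)(=O)OC
Why: O-Alkylation of the acidic 4-hydroxyl of a 4-hydroxy-2-pyrone (a vinylogous acid), which under carbonate and dimethyl sulfate should give the 4-methoxy-2-pyrone.

Step 10
Reactants: 17 (4R)-5-(tert-butyldimethylsilyloxy)-4-[2,2-dimethyl-5-(triisopropylsilyloxy)-2H-chromen-8-yl]-1-(triisopropylsilyloxy)pent-1-yne; 22 methyl 4,6-dimethoxy-2-oxo-2H-pyran-3-carboxylate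
Product: 24 methyl 3-[(2R)-3-(tert-butyldimethylsilyloxy)-2-[2,2-dimethyl-5-(triisopropylsilyloxy)-2H-chromen-8-yl]propyl]-4,6-dimethoxy-2-(triisopropylsilyloxy)benzoate, via bridged lactone 23 (not isolated)
Conditions: PhMe, 120 °C, sealed tube, excess of 22
Reagents that add atoms: none
Why: The diene of 22, made electron-poor by its lactone and ester carbonyls, and the electron-rich alkyne of 17 should combine in an asynchronous inverse-demand [4+2] cycloaddition in which the chain-bearing alkyne carbon bonds to pyrone C6 and the silyloxy-bearing carbon bonds to pyrone C3, giving the 2-oxabicyclo[2.2.2]octadienone 23, which then loses CO2 by a retro-[4+2] step. The closest known reaction type is the Diels–Alder/decarboxylation benzannulation of 3-carbalkoxy-2-pyrones with ynamines, alkoxyalkynes and siloxyalkynes. Ring A is closed by an intermolecular [4+2] cycloaddition that forms C8–C8a and C4a–C5, and it is aromatic as soon as CO2 leaves because the 2π partner is an alkyne. No stereocentre is created: the bridgehead centres of 23 vanish on cycloreversion, and the C3 centre, two atoms from the alkyne and not enolisable, is untouched. The step needs regioselectivity, secured by polarity matching (the nucleophilic alkyne β-carbon pairs with the vinylogous carbonyl position C6 and the oxygenated carbon ends up next to the ester), and chemoselectivity over the chromene alkene, secured by the much higher nucleophilicity of the siloxyalkyne. Because the two methoxy groups lower the reactivity of the diene, heat and an excess of 22 are planned.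

Step 11
Reactants: 24 methyl 3-[(2R)-3-(tert-butyldimethylsilyloxy)-2-[2,2-dimethyl-5-(triisopropylsilyloxy)-2H-chromen-8-yl]propyl]-4,6-dimethoxy-2-(triisopropylsilyloxy)benzoate
Product: 25 methyl 2-hydroxy-3-[(2R)-3-hydroxy-2-(5-hydroxy-2,2-dimethyl-2H-chromen-8-yl)propyl]-4,6-dimethoxybenzoate
Conditions: TBAF, AcOH, THF, 0 °C → rt
Reagents that add atoms: none
Why: Fluoride-mediated desilylation should cleave both aryl silyl ethers and the primary silyl ether in one operation, with acetic acid buffering to keep the liberated electron-rich phenols protonated.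

Step 12
Reactants: 25 methyl 2-hydroxy-3-[(2R)-3-hydroxy-2-(5-hydroxy-2,2-dimethyl-2H-chromen-8-yl)propyl]-4,6-dimethoxybenzoate
Product: 26 methyl (3R)-3-(5-hydroxy-2,2-dimethyl-2H-chromen-8-yl)-5,7-dimethoxy-3,4-dihydro-2H-chromene-8-carboxylate
Conditions: PPh3, DIAD, THF (0.01 M), 0 °C → rt
Reagents that add atoms: none
Why: Intramolecular Mitsunobu etherification in which the salicylate hydroxyl displaces the activated primary oxygen in a 6-exo-tet closure of ring C without touching C3, while the ring B phenol cannot reach the carbinol and high dilution should suppress its intermolecular alkylation.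

Step 13
Reactants: 26 methyl (3R)-3-(5-hydroxy-2,2-dimethyl-2H-chromen-8-yl)-5,7-dimethoxy-3,4-dihydro-2H-chromene-8-carboxylate
Product: 27 8-[(3R)-8-(hydroxymethyl)-5,7-dimethoxy-3,4-dihydro-2H-chromen-3-yl]-2,2-dimethyl-2H-chromen-5-ol
Conditions: LiAlH4 (excess), THF, 0 °C → rt; H2O, aq. NaOH work-up
Reagents that add atoms: none
Why: Hydride reduction of the hindered benzoate to the benzylic alcohol, with one extra hydride consumed by the phenol, and with C7 still a methyl ether so that no ortho-hydroxybenzyl over-reduction path is open.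

Step 14
Reactants: 27 8-[(3R)-8-(hydroxymethyl)-5,7-dimethoxy-3,4-dihydro-2H-chromen-3-yl]-2,2-dimethyl-2H-chromen-5-ol
Product: 28 (3R)-3-(5-hydroxy-2,2-dimethyl-2H-chromen-8-yl)-5,7-dimethoxy-3,4-dihydro-2H-chromene-8-carbaldehyde
Conditions: MnO2 (activated, excess), CH2Cl2, rt
Reagents that add atoms: none
Why: Benzylic alcohol oxidation by MnO2, which stops at the aldehyde and should tolerate the phenol and the chromene alkene under neutral conditions that suit the acid-labile trialkoxybenzyl alcohol.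

Step 15
Reactants: 28 (3R)-3-(5-hydroxy-2,2-dimethyl-2H-chromen-8-yl)-5,7-dimethoxy-3,4-dihydro-2H-chromene-8-carbaldehyde
Product: 29 (3R)-7-hydroxy-3-(5-hydroxy-2,2-dimethyl-2H-chromen-8-yl)-5-methoxy-3,4-dihydro-2H-chromene-8-carbaldehyde (target)
Conditions: MgI2·OEt2, PhMe, 70 °C; dil. HCl
Reagents that add atoms: none
Why: Chelation-assisted ether cleavage in which magnesium bridges the formyl oxygen and the ortho C7 methoxy oxygen and iodide removes that methyl by SN2 attack, while the C5 methoxy is not chelated and the β-branched C2 methylene of ring C resists iodide.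

Compound list
1 | 4-bromoresorcinol (4-bromobenzene-1,3-diol) | Oc1ccc(Br)c(O)c1 | starting material
2 | 2-bromo-5-(triisopropylsilyloxy)phenol | Oc1cc(O[Si](C(C)C)(C(C)C)C(C)C)ccc1Br | intermediate
3 | 3-chloro-3-methylbut-1-yne | C#CC(C)(C)Cl | starting material
4 | 1-bromo-2-[(2-methylbut-3-yn-2-yl)oxy]-4-(triisopropylsilyloxy)benzene | C#CC(C)(C)Oc1cc(O[Si](C(C)C)(C(C)C)C(C)C)ccc1Br | intermediate
5 | 6-bromo-2-(3-methylbuta-1,2-dien-1-yl)-3-(triisopropylsilyloxy)phenol (not isolated) | CC(C)=C=Cc1c(O)c(Br)ccc1O[Si](C(C)C)(C(C)C)C(C)C | intermediate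
6 | 8-bromo-2,2-dimethyl-5-(triisopropylsilyloxy)-2H-chromene | CC1(C)C=Cc2c(O[Si](C(C)C)(C(C)C)C(C)C)ccc(Br)c2O1 | intermediate
7 | [2,2-dimethyl-5-(triisopropylsilyloxy)-2H-chromen-8-yl]lithium (not isolated) | [Li]c1ccc(O[Si](C(C)C)(C(C)C)C(C)C)c2C=CC(C)(C)Oc12 | intermediate
8 | lithium [2,2-dimethyl-5-(triisopropylsilyloxy)-2H-chromen-8-yl]tri(propan-2-yloxy)borate (not isolated) | [Li+].CC(C)O[B-](OC(C)C)(OC(C)C)c1ccc(O[Si](C(C)C)(C(C)C)C(C)C)c2C=CC(C)(C)Oc12 | intermediate
9 | [2,2-dimethyl-5-(triisopropylsilyloxy)-2H-chromen-8-yl]boronic acid | OB(O)c1ccc(O[Si](C(C)C)(C(C)C)C(C)C)c2C=CC(C)(C)Oc12 | intermediate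
10 | (tert-butyldimethylsilyloxy)acetaldehyde | CC(C)(C)[Si](C)(C)OCC=O | starting material
11 | methyl (triphenylphosphoranylidene)acetate | COC(=O)C=P(c1ccccc1)(c1ccccc1)c1ccccc1 | starting material
12 | methyl (2E)-4-(tert-butyldimethylsilyloxy)but-2-enoate | COC(=O)/C=C/CO[Si](C)(C)C(C)(C)C | intermediate
13 | methyl (3R)-4-(tert-butyldimethylsilyloxy)-3-[2,2-dimethyl-5-(triisopropylsilyloxy)-2H-chromen-8-yl]butanoate | COC(=O)C[C@H](c1ccc(O[Si](C(C)C)(C(C)C)C(C)C)c2c1OC(C)(C)C=C2)CO[Si](C)(C)C(C)(C)C | intermediate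
14 | dibromomethane | BrCBr | starting material
15 | lithium (4R)-1,1-dibromo-5-(tert-butyldimethylsilyloxy)-4-[2,2-dimethyl-5-(triisopropylsilyloxy)-2H-chromen-8-yl]pent-1-en-2-olate (not isolated) | [Li+].[O-]C(=C(Br)Br)C[C@H](c1ccc(O[Si](C(C)C)(C(C)C)C(C)C)c2c1OC(C)(C)C=C2)CO[Si](C)(C)C(C)(C)C | intermediate
16 | lithium (4R)-5-(tert-butyldimethylsilyloxy)-4-[2,2-dimethyl-5-(triisopropylsilyloxy)-2H-chromen-8-yl]pent-1-yn-1-olate (not isolated) | [Li+].[O-]C#CC[C@H](c1ccc(O[Si](C(C)C)(C(C)C)C(C)C)c2c1OC(C)(C)C=C2)CO[Si](C)(C)C(C)(C)C | intermediate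
17 | (4R)-5-(tert-butyldimethylsilyloxy)-4-[2,2-dimethyl-5-(triisopropylsilyloxy)-2H-chromen-8-yl]-1-(triisopropylsilyloxy)pent-1-yne | CC(C)[Si](C(C)C)(C(C)C)OC#CC[C@H](c1ccc(O[Si](C(C)C)(C(C)C)C(C)C)c2c1OC(C)(C)C=C2)CO[Si](C)(C)C(C)(C)C | intermediate
18 | malonyl dichloride | O=C(Cl)CC(=O)Cl | starting material
19 | 6-chloro-4-hydroxy-2-oxo-2H-pyran-3-carbonyl chloride (not isolated) | O=C(Cl)C1=C(O)C=C(Cl)OC1=O | intermediate
20 | methyl 6-chloro-4-hydroxy-2-oxo-2H-pyran-3-carboxylate (not isolated) | COC(=O)C1=C(O)C=C(Cl)OC1=O | intermediate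
21 | methyl 4-hydroxy-6-methoxy-2-oxo-2H-pyran-3-carboxylate | COC(=O)C1=C(O)C=C(OC)OC1=O | intermediate
22 | methyl 4,6-dimethoxy-2-oxo-2H-pyran-3-carboxylate | COC(=O)C1=C(OC)C=C(OC)OC1=O | intermediate
23 | methyl 7-[(2R)-3-(tert-butyldimethylsilyloxy)-2-[2,2-dimethyl-5-(triisopropylsilyloxy)-2H-chromen-8-yl]propyl]-1,5-dimethoxy-3-oxo-8-(triisopropylsilyloxy)-2-oxabicyclo[2.2.2]octa-5,7-diene-4-carboxylate (not isolated; bridgehead centres undefined) | COC(=O)C12C(=O)OC(OC)(C=C1OC)C(C[C@H](c1ccc(O[Si](C(C)C)(C(C)C)C(C)C)c3c1OC(C)(C)C=C3)CO[Si](C)(C)C(C)(C)C)=C2O[Si](C(C)C)(C(C)C)C(C)C | intermediate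
24 | methyl 3-[(2R)-3-(tert-butyldimethylsilyloxy)-2-[2,2-dimethyl-5-(triisopropylsilyloxy)-2H-chromen-8-yl]propyl]-4,6-dimethoxy-2-(triisopropylsilyloxy)benzoate | COC(=O)c1c(OC)cc(OC)c(C[C@H](c2ccc(O[Si](C(C)C)(C(C)C)C(C)C)c3c2OC(C)(C)C=C3)CO[Si](C)(C)C(C)(C)C)c1O[Si](C(C)C)(C(C)C)C(C)C | intermediate
25 | methyl 2-hydroxy-3-[(2R)-3-hydroxy-2-(5-hydroxy-2,2-dimethyl-2H-chromen-8-yl)propyl]-4,6-dimethoxybenzoate | COC(=O)c1c(OC)cc(OC)c(C[C@H](c2ccc(O)c3c2OC(C)(C)C=C3)CO)c1O | intermediate
26 | methyl (3R)-3-(5-hydroxy-2,2-dimethyl-2H-chromen-8-yl)-5,7-dimethoxy-3,4-dihydro-2H-chromene-8-carboxylate | COc1cc(OC)c(C(=O)OC)c2c1C[C@H](c1ccc(O)c3c1OC(C)(C)C=C3)CO2 | intermediate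
27 | 8-[(3R)-8-(hydroxymethyl)-5,7-dimethoxy-3,4-dihydro-2H-chromen-3-yl]-2,2-dimethyl-2H-chromen-5-ol | COc1cc(OC)c(CO)c2c1C[C@H](c1ccc(O)c3c1OC(C)(C)C=C3)CO2 | intermediate
28 | (3R)-3-(5-hydroxy-2,2-dimethyl-2H-chromen-8-yl)-5,7-dimethoxy-3,4-dihydro-2H-chromene-8-carbaldehyde | COc1cc(OC)c(C=O)c2c1C[C@H](c1ccc(O)c3c1OC(C)(C)C=C3)CO2 | intermediate
29 | (3R)-7-hydroxy-3-(5-hydroxy-2,2-dimethyl-2H-chromen-8-yl)-5-methoxy-3,4-dihydro-2H-chromene-8-carbaldehyde | COc1cc(O)c(C=O)c2c1C[C@H](c1ccc(O)c3c1OC(C)(C)C=C3)CO2 | target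

Total step count: 15. Longest linear sequence: 12 steps (steps 1, 2, 3, 4, 6, 7, 10, 11, 12, 13, 14, 15).

Steps most likely to fail

Step 10. The cycloaddition to a pyrone carrying two donor groups may be slow, so that thermal silyl migration of the siloxyalkyne to a silylketene, or its protonation by traces of acid, could consume the alkyne first. The fallback swaps the alkyne for a more nucleophilic and thermally sturdier alkene partner that aromatises by elimination. It sets out from ester 13 and comes back at 25. Ester 13 is homologated as in step 7, but ynolate 16 is quenched with water instead of the silyl triflate, which should give (4R)-5-(tert-butyldimethylsilyloxy)-4-[2,2-dimethyl-5-(triisopropylsilyloxy)-2H-chromen-8-yl]pentanoic acid F1. Double deprotonation and silylation (LiN(i-Pr)2, Me3SiCl, THF, −78 °C) converts it into the ketene bis(trimethylsilyl) acetal (4R)-5-(tert-butyldimethylsilyloxy)-4-[2,2-dimethyl-5-(triisopropylsilyloxy)-2H-chromen-8-yl]-1,1-bis(trimethylsilyloxy)pent-1-ene F2. Heating F2 with pyrone 22 in toluene should bring about the inverse-demand Diels–Alder addition of a ketene acetal to a 3-carbalkoxy-2-pyrone with the same orientation, loss of CO2 and elimination of trimethylsilanol from the dihydrobenzene. Aqueous work-up then frees the salicylate methyl 3-[(2R)-3-(tert-butyldimethylsilyloxy)-2-[2,2-dimethyl-5-(triisopropylsilyloxy)-2H-chromen-8-yl]propyl]-2-hydroxy-4,6-dimethoxybenzoate F3. Treatment of F3 under the conditions of step 11 gives 25.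

Step 6. Transmetalation of the ortho-substituted, electron-rich boronic acid may be slow, so that protodeboronation wins, or face selection on the acyclic enoate may be incomplete. The fallback replaces catalyst control by auxiliary control and needs no boronic acid. It sets out from bromide 6 and aldehyde 10 and comes back at 13. Masamune–Roush olefination of 10 with (4S)-3-[(diethoxyphosphoryl)acetyl]-4-phenyl-1,3-oxazolidin-2-one (LiCl, i-Pr2NEt, MeCN) gives (4S)-3-[(2E)-4-(tert-butyldimethylsilyloxy)but-2-enoyl]-4-phenyl-1,3-oxazolidin-2-one F4. The aryl Grignard reagent made from 6 (Mg, THF) is added with CuBr·SMe2 at −40 °C; in the magnesium-chelated s-cis imide the aryl group should enter anti to the phenyl substituent. This gives (4S)-3-[(3R)-4-(tert-butyldimethylsilyloxy)-3-[2,2-dimethyl-5-(triisopropylsilyloxy)-2H-chromen-8-yl]butanoyl]-4-phenyl-1,3-oxazolidin-2-one F5. Methanolysis (NaOMe, MeOH, 0 °C) releases the auxiliary and gives 13.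

Step 7. The carbenoid rearrangement to the ynolate may be incomplete, or the sequence of three strong lithium bases may metalate the substrate or cleave a silyl ether. The fallback makes the ynolate by oxidising an acetylide instead of homologating the ester. It sets out from 13 and comes back at ynolate 16 and thus 17. Reduction with i-Bu2AlH (CH2Cl2, −78 °C) gives (3R)-4-(tert-butyldimethylsilyloxy)-3-[2,2-dimethyl-5-(triisopropylsilyloxy)-2H-chromen-8-yl]butanal F6. Ohira–Bestmann homologation (dimethyl (1-diazo-2-oxopropyl)phosphonate, K2CO3, MeOH, 0 °C) gives (4R)-5-(tert-butyldimethylsilyloxy)-4-[2,2-dimethyl-5-(triisopropylsilyloxy)-2H-chromen-8-yl]pent-1-yne F7. Deprotonation with LiN(SiMe3)2 and oxidation of the lithium acetylide with lithium tert-butyl peroxide (from t-BuOOH and LiN(SiMe3)2, THF, −78 → 0 °C) generates 16, which TIPSOTf silylates to 17.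

Further compounds
F1 | step 10 | (4R)-5-(tert-butyldimethylsilyloxy)-4-[2,2-dimethyl-5-(triisopropylsilyloxy)-2H-chromen-8-yl]pentanoic acid | OC(=O)CC[C@H](c1ccc(O[Si](C(C)C)(C(C)C)C(C)C)c2c1OC(C)(C)C=C2)CO[Si](C)(C)C(C)(C)C
F2 | step 10 | (4R)-5-(tert-butyldimethylsilyloxy)-4-[2,2-dimethyl-5-(triisopropylsilyloxy)-2H-chromen-8-yl]-1,1-bis(trimethylsilyloxy)pent-1-ene | C[Si](C)(C)OC(O[Si](C)(C)C)=CC[C@H](c1ccc(O[Si](C(C)C)(C(C)C)C(C)C)c2c1OC(C)(C)C=C2)CO[Si](C)(C)C(C)(C)C
F3 | step 10 | methyl 3-[(2R)-3-(tert-butyldimethylsilyloxy)-2-[2,2-dimethyl-5-(triisopropylsilyloxy)-2H-chromen-8-yl]propyl]-2-hydroxy-4,6-dimethoxybenzoate | COC(=O)c1c(OC)cc(OC)c(C[C@H](c2ccc(O[Si](C(C)C)(C(C)C)C(C)C)c3c2OC(C)(C)C=C3)CO[Si](C)(C)C(C)(C)C)c1O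
F4 | step 6 | (4S)-3-[(2E)-4-(tert-butyldimethylsilyloxy)but-2-enoyl]-4-phenyl-1,3-oxazolidin-2-one | O=C1OC[C@H](c2ccccc2)N1C(=O)/C=C/CO[Si](C)(C)C(C)(C)C
F5 | step 6 | (4S)-3-[(3R)-4-(tert-butyldimethylsilyloxy)-3-[2,2-dimethyl-5-(triisopropylsilyloxy)-2H-chromen-8-yl]butanoyl]-4-phenyl-1,3-oxazolidin-2-one | O=C1OC[C@H](c2ccccc2)N1C(=O)C[C@H](c1ccc(O[Si](C(C)C)(C(C)C)C(C)C)c3c1OC(C)(C)C=C3)CO[Si](C)(C)C(C)(C)C
F6 | step 7 | (3R)-4-(tert-butyldimethylsilyloxy)-3-[2,2-dimethyl-5-(triisopropylsilyloxy)-2H-chromen-8-yl]butanal | O=CC[C@H](c1ccc(O[Si](C(C)C)(C(C)C)C(C)C)c2c1OC(C)(C)C=C2)CO[Si](C)(C)C(C)(C)C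
F7 | step 7 | (4R)-5-(tert-butyldimethylsilyloxy)-4-[2,2-dimethyl-5-(triisopropylsilyloxy)-2H-chromen-8-yl]pent-1-yne | C#CC[C@H](c1ccc(O[Si](C(C)C)(C(C)C)C(C)C)c2c1OC(C)(C)C=C2)CO[Si](C)(C)C(C)(C)C
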